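The runs are calculated with constants of no real substance, noise included.

Decide first what you expect to stop the target in maple: the clock or the second substrate.

common to all: starting material 48 mM; gas 10 mM (held)

| flask | second substrate | temperature | remark | time |
|---|---|---|---|---|
| grey | 4.8 mM | 70 °C | run made earlier |  |
| maple | 9.60 mM | 70 °C |  | 80 min |
| elm | 9.60 mM | 100 °C |  | 80 min |
| cedar | 9.60 mM | 40 °C |  | 80 min |

- grey (time / min: target / %, starting material / %): 0.667: 0, 99.8; 1.00: 0, 99.5; 1.33: 0.5, 99.6; 2.50: 0.8, 99.0; 3.00: 1.6, 98.3; 5.00: 2.9, 96.4; 8.00: 4.9, 93.8

(standard deviation of a reading: 0.3 percentage points)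

- at the start none of the gas is in solution
- the earlier runs do not show what temperature does; that part of a forecast is a guess

- the flask with the highest amount of target, in percent of the starting material charged ("all alike" if they lie within 1.5 percentage points) (maple / elm / cedar / all alike)
- final target, as a percentage of the starting material charged, in maple
- final target, as a percentage of the starting material charged, in elm
- final target, as a percentage of the starting material charged, in cedar

Take the last grey reading, 4.9% of target after 8.00 min, and stretch that pace over maple's 80 min, which gives 49.0%. Call this fraction of the charge, carried to target at the grey pace in the time allowed, the reach. Maple's reach is smaller than the whole charge, so by my reckoning the clock ends maple with starting material left over.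

The rival limit is the second substrate, charged at 20.0% of the starting material. But in grey the target had reached 2.35 mM, half of the 4.8 mM of second substrate charged, and the last gain, 2 percentage points in 3.00 min, is as steep as the gain before it, 1.3 points in 2.00 min. So I commit to about 49.0% for maple. One number is not enough for the other flasks, though, since the reach was read at 70 °C and says nothing about elm or cedar.

The forecast picks maple as the flask with the most target and puts it at 18%, with 16.5% for elm and 7% for cedar, holding that “the second substrate, at 20% of the starting material, should cap the yield if consumed 1:1”.

    starting material + partner → target (k = 0.00910 M⁻¹ s⁻¹, Ea = 46.0 kJ mol⁻¹)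
    second substrate + partner → second product (k = 0.00230 M⁻¹ s⁻¹, Ea = 52.0 kJ mol⁻¹)
    starting material + second substrate → cross product (k = 3.90 × 10⁻⁴ M⁻¹ s⁻¹, Ea = 82.0 kJ mol⁻¹)
    gas ⇌ partner, rate k4*(csat - [partner]) (kL = 0.00310 s⁻¹)
    partner → decomposed reagent (k = 2.10 × 10⁻⁴ s⁻¹, Ea = 92.0 kJ mol⁻¹)
    (constants at 40 °C)

Maple gives 45.1%, 3.9 points below its reach, with 43.4% of the starting material and 31.2% of its own charge of second substrate left; cedar gives 29.0%. The neighbour flask, elm's recipe run at 75 °C, gives 42.4%, while elm gives 22.9%, half of the reach read at 70 °C. In elm the partner stands at 0.449 mM after 80.0 min, far less than the 3.58 mM in maple. Elm by then holds 131 mM of decomposed reagent against 11.0 mM of target.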